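**Retrosynthetic overview**
- The target is two copies of one C7 bromocatechol unit (5-bromo-3,4-dioxygenated benzyl). The only skeletal bond to make is the tetra-ortho-substituted diaryl ether between O3 of ring A (the 2,5-dibromo ring) and C2 of ring B (the carbon between C1–CH2OH and the C3/C4 catechol).
- Key disconnection, a biomimetic cross-coupling of two monomers: the O3(A)–C2(B) bond is formed by conjugate addition of the ring-A phenoxide to the C3/C4 o-quinone of ring B. The contiguous O2/O3/O4 pattern of ring B is what such a quinone gives when captured at C2, and the ring-B catechol is returned free.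
- Both monomers come from one commercial bromocatechol aldehyde: ring A by 4-O-methylation and bromination ortho to the remaining OH, ring B by oxidation in the flask.
- The benzylic carbons stay as CHO through the coupling, because the formyl group on the quinone steers the attack to C2. Demethylation and a double reduction finish the route.
- No ring is formed (both arenes are bought) and no stereocentre has to be set.

Key step: step 3

Remark: the SMILES has no stereodescriptor and the molecule has no stereocentre; the diaryl ether axis is assumed not to be configurationally stable, so the target is treated as the achiral compound drawn. Locants for ring A and ring B in the text follow the benzaldehyde numbering (C1 bears CHO or CH2OH).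

**Step 1**
Reactants: 1 3-bromo-4,5-dihydroxybenzaldehyde
Product: 2 3-bromo-5-hydroxy-4-methoxybenzaldehyde
Conditions: MeI (1.1 equiv), Li2CO3 (1.1 equiv), DMF, 40 °C
Reagents that add atoms: iodomethane, CI
Why: The 4-OH (para to CHO, ortho to Br) is the more acidic hydroxyl, so the weak base should form its phenoxide selectively and Williamson O-methylation should leave the 5-OH (the future ether oxygen) free.

**Step 2**
Reactants: 2 3-bromo-5-hydroxy-4-methoxybenzaldehyde
Product: 3 2,5-dibromo-3-hydroxy-4-methoxybenzaldehyde
Conditions: Br2 (1.05 equiv), NaOAc, cat. Fe powder, AcOH, rt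
Reagents that add atoms: bromine, BrBr
Why: Electrophilic aromatic bromination should go ortho to the free phenol, between OH and CHO, which is the regiochemistry established for isovanillin under these conditions; the para position is further shielded by the flanking Br and CHO.

**Step 3**
Reactants: 1 3-bromo-4,5-dihydroxybenzaldehyde; 3 2,5-dibromo-3-hydroxy-4-methoxybenzaldehyde
Product: 6 5-bromo-2-(2,5-dibromo-3-formyl-6-methoxyphenoxy)-3,4-dihydroxybenzaldehyde, via o-quinone aldehyde 4 (not isolated), via dienone sigma-adduct 5 (not isolated)
Conditions: (a) 1, Ag2O (1.5 equiv), MgSO4, THF, –20 °C, dark, 10 min, cold filtration under Ar; (b) filtrate added slowly to 3 (1.5 equiv), Cs2CO3 (1.5 equiv), 4 Å MS, MeCN/DMF, –40 → 0 °C; (c) dilute aq. HCl/Na2S2O4 work-up, excess 3 recovered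
Reagents that add atoms: none
Why: Proposed new method: the cesium phenoxide of 3 should add through oxygen to C2 of o-quinone 4 (the ring CH between the formyl-bearing C1 and the C3 carbonyl), which is both the β-carbon of the enal O=CH–C1=C2 and the δ-carbon of the dienone O=C4–C5=C6–C1=C2, giving sigma-adduct 5 whose anion is delocalized onto O4 and the formyl oxygen; enolization of 5 then restores the catechol and makes the addition irreversible. The closest known reaction types are oxa- and thia-Michael additions of heteronucleophiles to o-quinones generated from catechols, and the addition–elimination of phenoxides on haloquinones to give aryloxyquinones; the same sense of coupling (a meta-hydroxyl oxygen onto the ring carbon ortho to the carbonyl substituent) is assumed for the diaryl ether links of galloyl-derived natural products. No ring is closed and no stereocentre persists, since 5 is a transient racemic sp3 adduct that aromatizes. The step needs site selectivity among three ring positions of 4 and O- over C-attack: only C2 is activated by the formyl group, the competing 1,4-site C6 is flanked by C5–Br and the formyl-bearing carbon, ipso attack at C5–Br lacks enal activation, and the only free carbon of the phenoxide (para to O–) is flanked by CHO and Br and deactivated. Oxidizing 1 separately with Ag2O keeps the oxidant away from 3 and from the product, and the dithionite wash is a safeguard that should return any product re-oxidized by excess 4 to catechol 6.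

**Step 4**
Reactants: 6 5-bromo-2-(2,5-dibromo-3-formyl-6-methoxyphenoxy)-3,4-dihydroxybenzaldehyde
Product: 7 5-bromo-2-(2,5-dibromo-3-formyl-6-hydroxyphenoxy)-3,4-dihydroxybenzaldehyde
Conditions: BBr3 (6 equiv), CH2Cl2, –78 → 0 °C; then ice-water
Reagents that add atoms: none
Why: BBr3 cleavage of the single alkyl aryl ether (a di-ortho-flanked OMe) should leave the diaryl ether, aryl bromides and aldehydes intact at or below 0 °C, and placing it before the reduction keeps benzylic alcohols away from BBr3.

**Step 5**
Reactants: 7 5-bromo-2-(2,5-dibromo-3-formyl-6-hydroxyphenoxy)-3,4-dihydroxybenzaldehyde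
Product: 8 6-bromo-3-[2,5-dibromo-6-hydroxy-3-(hydroxymethyl)phenoxy]-4-(hydroxymethyl)benzene-1,2-diol (target)
Conditions: NaBH4 (excess), THF/H2O, 0 °C → rt; then aq. NH4Cl to pH 6, no alcohol solvent, no strong acid
Reagents that add atoms: none
Why: NaBH4 reduction of both aryl aldehydes to benzylic alcohols is standard for polybrominated hydroxybenzaldehydes and leaves aryl bromides, phenols and the diaryl ether untouched; the buffered, alcohol-free work-up should avoid quinone-methide solvolysis of the p-hydroxybenzyl alcohols.

**Compound list**
1 | 3-bromo-4,5-dihydroxybenzaldehyde | O=Cc1cc(O)c(O)c(Br)c1 | starting material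
2 | 3-bromo-5-hydroxy-4-methoxybenzaldehyde | O=Cc1cc(O)c(OC)c(Br)c1 | intermediate
3 | 2,5-dibromo-3-hydroxy-4-methoxybenzaldehyde | O=Cc1cc(Br)c(OC)c(O)c1Br | intermediate
4 | 5-bromo-3,4-dioxocyclohexa-1,5-diene-1-carbaldehyde (o-quinone of 1) | O=CC1=CC(=O)C(=O)C(Br)=C1 | intermediate (not isolated)
5 | 3-bromo-6-(2,5-dibromo-3-formyl-6-methoxyphenoxy)-4-hydroxy-5-oxocyclohexa-1,3-diene-1-carbaldehyde (racemic sigma-adduct) | O=CC1=CC(Br)=C(O)C(=O)C1Oc1c(Br)c(C=O)cc(Br)c1OC | intermediate (not isolated)
6 | 5-bromo-2-(2,5-dibromo-3-formyl-6-methoxyphenoxy)-3,4-dihydroxybenzaldehyde | O=Cc1cc(Br)c(O)c(O)c1Oc1c(Br)c(C=O)cc(Br)c1OC | intermediate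
7 | 5-bromo-2-(2,5-dibromo-3-formyl-6-hydroxyphenoxy)-3,4-dihydroxybenzaldehyde | O=Cc1cc(Br)c(O)c(O)c1Oc1c(Br)c(C=O)cc(Br)c1O | intermediate
8 | 6-bromo-3-[2,5-dibromo-6-hydroxy-3-(hydroxymethyl)phenoxy]-4-(hydroxymethyl)benzene-1,2-diol | OCc1cc(Br)c(O)c(Oc2c(CO)cc(Br)c(O)c2O)c1Br | target

**Step count and risks**
Total steps: 5. Longest linear sequence: 5 (1 → 2 → 3 → 6 → 7 → 8; compound 1 enters again in step 3).

Steps most likely to fail:

1. Step 3 (Proposed new method). What may go wrong: addition of the phenoxide at the wrong quinone position (1,4-addition at C6 or ipso attack at C5–Br), C- instead of O-arylation, hydration or self-condensation of the quinone before it is trapped, and redox exchange between product and remaining quinone. Fallback with known chemistry (SNAr, then late bromination), setting out from 3 and coming back at 7: the potassium phenoxide of 3 (K2CO3, DMF, 110 °C) should displace fluoride from commercial 2-fluoro-3,4-dimethoxybenzaldehyde (O=Cc1ccc(OC)c(OC)c1F), whose C–F bond is activated by the ortho formyl group, to give 2-(2,5-dibromo-3-formyl-6-methoxyphenoxy)-3,4-dimethoxybenzaldehyde F1. BBr3 in CH2Cl2 should then remove all three methyl groups to give 2-(2,5-dibromo-3-formyl-6-hydroxyphenoxy)-3,4-dihydroxybenzaldehyde F2. One equivalent of Br2 (NaOAc, AcOH, rt) should brominate ring B ortho to its 4-OH and meta to CHO, the position brominated in 3,4-dihydroxybenzaldehyde itself, while ring A has no activated free position; this gives 7.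

2. Step 2. What may go wrong: bromination para instead of ortho to the phenol, or over-bromination and ipso substitution. Fallback (directed ortho-metalation in place of electrophilic substitution), setting out from 2 and coming back at 3: 2 is converted to its MOM ether, 3-bromo-4-methoxy-5-(methoxymethoxy)benzaldehyde F3 (MOMCl, i-Pr2NEt, CH2Cl2), and then to the dimethyl acetal, 1-bromo-5-(dimethoxymethyl)-2-methoxy-3-(methoxymethoxy)benzene F4 (HC(OMe)3, cat. PPTS, MeOH). LiTMP in THF at –78 °C should deprotonate the one position flanked by both directing groups (OMOM and the acetal), and quenching with 1,2-dibromotetrachloroethane should give 1,4-dibromo-5-(dimethoxymethyl)-2-methoxy-3-(methoxymethoxy)benzene F5. Aqueous HCl in THF should remove acetal and MOM together and return 3.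

3. Step 5. What may go wrong: slow hydride transfer to aldehydes deactivated by para-phenoxide formation, and acid-triggered quinone-methide formation (solvolysis, oligomerization) of the product during work-up. Fallback (mask, reduce, unmask), setting out from 7 and coming back at 8: 7 is peracetylated (Ac2O, pyridine, CH2Cl2) to the tri-O-acetate of 7, with all three phenols as acetates and both CHO groups intact, F6. BH3·THF at 0 °C should reduce the two neutral aldehydes to give the tri-O-acetate of the target, with both CH2OH groups free, F7. Methanolysis (K2CO3, MeOH, 0 °C, then pH 6 phosphate buffer) should release 8.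

**Further compounds**
F1 | step 3 | 2-(2,5-dibromo-3-formyl-6-methoxyphenoxy)-3,4-dimethoxybenzaldehyde | O=Cc1ccc(OC)c(OC)c1Oc1c(Br)c(C=O)cc(Br)c1OC
F2 | step 3 | 2-(2,5-dibromo-3-formyl-6-hydroxyphenoxy)-3,4-dihydroxybenzaldehyde | O=Cc1ccc(O)c(O)c1Oc1c(Br)c(C=O)cc(Br)c1O
F3 | step 2 | 3-bromo-4-methoxy-5-(methoxymethoxy)benzaldehyde | O=Cc1cc(Br)c(OC)c(OCOC)c1
F4 | step 2 | 1-bromo-5-(dimethoxymethyl)-2-methoxy-3-(methoxymethoxy)benzene | COC(OC)c1cc(Br)c(OC)c(OCOC)c1
F5 | step 2 | 1,4-dibromo-5-(dimethoxymethyl)-2-methoxy-3-(methoxymethoxy)benzene | COC(OC)c1cc(Br)c(OC)c(OCOC)c1Br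
F6 | step 5 | tri-O-acetate of 7: 6-bromo-3-(6-acetoxy-2,5-dibromo-3-formylphenoxy)-4-formyl-1,2-phenylene diacetate | O=Cc1cc(Br)c(OC(C)=O)c(OC(C)=O)c1Oc1c(Br)c(C=O)cc(Br)c1OC(C)=O
F7 | step 5 | tri-O-acetate of 8: 6-bromo-3-[6-acetoxy-2,5-dibromo-3-(hydroxymethyl)phenoxy]-4-(hydroxymethyl)-1,2-phenylene diacetate | OCc1cc(Br)c(OC(C)=O)c(OC(C)=O)c1Oc1c(Br)c(CO)cc(Br)c1OC(C)=O
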